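Both halves of the target are (2S)-2-arylchroman-4-ones, so each aryl–C2 bond is made by asymmetric conjugate arylation of a chromone. Everything rests on the bond between C2 of the pyranone ring C of the 5,7-dihydroxyflavanone unit and the para carbon of its 4-aryloxyphenyl ring. At the chromone oxidation level this C2 is the β-carbon of the vinylogous ester O1–C2=C3–C4=O. One rhodium-catalysed 1,4-addition joins the two fragments, sets C2 as (S) under ligand control and leaves the flavanone oxidation level. The precursors are a boronic acid that already carries the diaryl ether and the complete benzyl-protected 7-methoxyflavanone unit, and 5,7-bis(benzyloxy)chromone.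

Key step: step 9

Assumption: the (S)-configured biaryl bisphosphine is taken to give the (2S)-flavanone, by analogy with the sense of induction of (S)-biaryl bisphosphine rhodium catalysts on cyclic enones. If the sense were opposite, the antipodal ligand would be used in steps 7 and 9.

Ligand used in steps 7 and 9: (S)-MeO-F12-BIPHEP = (S)-(6,6'-dimethoxybiphenyl-2,2'-diyl)bis[bis(3,4,5-trifluorophenyl)phosphine].

Step 1
Reactants: 1 5,7-dihydroxychromone
Product: 2 5-hydroxy-7-methoxychromone
Conditions: MeI (1.1 equiv), K2CO3 (1.1 equiv), acetone, reflux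
Reagents that add atoms: iodomethane, CI
Why: Williamson etherification; the 7-OH is the acidic vinylogous acid while the 5-OH is locked in a hydrogen bond to the C4 carbonyl, so one equivalent of MeI should alkylate O7 only.

Step 2
Reactants: 2 5-hydroxy-7-methoxychromone
Product: 3 5-(benzyloxy)-7-methoxychromone
Conditions: BnBr (1.5 equiv), K2CO3 (2 equiv), DMF, 70 °C
Reagents that add atoms: benzyl bromide, BrCc1ccccc1
Why: Williamson etherification in a dipolar aprotic solvent with heating overcomes the chelation of the 5-OH and masks the only acidic proton of the acceptor.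

Step 3
Reactants: 1 5,7-dihydroxychromone
Product: 4 5,7-bis(benzyloxy)chromone
Conditions: BnBr (2.5 equiv), K2CO3 (3 equiv), DMF, 70 °C
Reagents that add atoms: benzyl bromide, BrCc1ccccc1
Why: Double Williamson etherification under the forcing conditions of step 2 should benzylate both the free 7-OH and the chelated 5-OH.

Step 4
Reactants: 5 2-(benzyloxy)phenol; 6 1-chloro-4-iodobenzene
Product: 7 1-(benzyloxy)-2-(4-chlorophenoxy)benzene
Conditions: CuI (10 mol %), picolinic acid (20 mol %), K3PO4 (2 equiv), DMSO, 90 °C
Reagents that add atoms: none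
Why: Copper-catalysed Ullmann-type diaryl ether synthesis; the C–I bond reacts far faster than the C–Cl bond, so the chloride is kept as the latent boron site of the 4-aryloxyphenyl ring.

Step 5
Reactants: 7 1-(benzyloxy)-2-(4-chlorophenoxy)benzene
Product: 8 1-(benzyloxy)-4-bromo-2-(4-chlorophenoxy)benzene
Conditions: NBS (1.05 equiv), MeCN, 0 °C to rt, dark
Reagents that add atoms: N-bromosuccinimide, O=C1CCC(=O)N1Br
Why: Electrophilic aromatic bromination should go para to the benzyloxy group, the stronger donor, because the aryloxy oxygen shares its lone pair with the chlorophenyl ring, which is itself deactivated and blocked at its para position.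

Step 6
Reactants: 8 1-(benzyloxy)-4-bromo-2-(4-chlorophenoxy)benzene
Product: 11 [4-(benzyloxy)-3-(4-chlorophenoxy)phenyl]boronic acid, via aryllithium 9 (not isolated), via lithium aryltriisopropoxyborate 10 (not isolated)
Conditions: n-BuLi (1.1 equiv), THF, −78 °C; B(OiPr)3 (1.5 equiv), −78 °C to rt; 1 M aq HCl
Reagents that add atoms: triisopropyl borate, CC(C)OB(OC(C)C)OC(C)C; water, O
Why: Bromine–lithium exchange at −78 °C is much faster than attack on the aryl chloride or the benzylic position, and borate trapping followed by acidic hydrolysis gives the boronic acid.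

Step 7
Reactants: 11 [4-(benzyloxy)-3-(4-chlorophenoxy)phenyl]boronic acid; 3 5-(benzyloxy)-7-methoxychromone
Product: 12 (2S)-5-(benzyloxy)-2-[4-(benzyloxy)-3-(4-chlorophenoxy)phenyl]-7-methoxychroman-4-one
Conditions: 11 (1.5 equiv), [Rh(OH)(cod)]2 (1.5 mol %), (S)-MeO-F12-BIPHEP (3.3 mol %), toluene, H2O (2 equiv), 25 °C
Reagents that add atoms: none
Why: Hayashi–Miyaura asymmetric 1,4-addition of an arylboronic acid to a 4-chromone; the (S)-bisphosphine on rhodium selects the face of C2=C3 in the insertion step and so sets C2 as (S), and the aryl chloride is inert to monovalent rhodium at room temperature.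

Step 8
Reactants: 12 (2S)-5-(benzyloxy)-2-[4-(benzyloxy)-3-(4-chlorophenoxy)phenyl]-7-methoxychroman-4-one
Product: 13 [4-[2-(benzyloxy)-5-[(2S)-5-(benzyloxy)-7-methoxy-4-oxochroman-2-yl]phenoxy]phenyl]boronic acid
Conditions: B2(OH)4 (2.5 equiv), PdCl(XPhos)(2'-aminobiphenyl-2-yl) (second-generation XPhos palladacycle, 2 mol %), XPhos (4 mol %), KOAc (3 equiv), EtOH, 80 °C; mildly acidic aqueous work-up
Reagents that add atoms: tetrahydroxydiboron, OB(O)B(O)O
Why: Miyaura-type borylation of an aryl chloride with tetrahydroxydiboron (oxidative addition to zerovalent palladium/XPhos, acetate-assisted transmetalation from the B–B bond, reductive elimination) gives the boronic acid directly, and acetate is too weak a base to enolise the C4 ketone appreciably, so C2 should keep its configuration.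

Step 9
Reactants: 13 [4-[2-(benzyloxy)-5-[(2S)-5-(benzyloxy)-7-methoxy-4-oxochroman-2-yl]phenoxy]phenyl]boronic acid; 4 5,7-bis(benzyloxy)chromone
Product: 14 (2S)-5,7-bis(benzyloxy)-2-[4-[2-(benzyloxy)-5-[(2S)-5-(benzyloxy)-7-methoxy-4-oxochroman-2-yl]phenoxy]phenyl]chroman-4-one (tetra-O-benzyl ether of the target)
Conditions: 4 (1.5 equiv), [Rh(OH)(cod)]2 (2.5 mol %), (S)-MeO-F12-BIPHEP (5.5 mol %), toluene/CH2Cl2 (4:1), H2O (2 equiv), 25–30 °C
Reagents that add atoms: none
Why: This is a Hayashi–Miyaura asymmetric 1,4-addition, the known reaction type that turns 4-chromones and arylboronic acids into flavanones: the hydroxorhodium bisphosphine complex (monovalent rhodium) takes the aryl group from the boron of 13, the aryl–rhodium species adds syn across C2=C3 of 4 with the aryl group going to the β-carbon C2, and water protonates the resulting oxa-π-allyl rhodium enolate at C3 and restores the hydroxo complex. No ring is closed; ring C is already present in 4 and only changes from pyranone to dihydropyranone. The new stereocentre C2 is controlled by the (S)-bisphosphine, which differentiates the faces of the bound chromone in the insertion step, while the existing stereocentre of 13 lies nine bonds away across the diaryl ether and should exert no matched or mismatched effect. The step needs 1,4- over 1,2-selectivity, which the substrates secure because the C4 ketones of 13 and 14 are electron-rich 2,4,6-trioxygenated aryl ketones flanked by a 5-benzyloxy group and are far less electrophilic towards aryl–rhodium than the unhindered C2=C3 bond. It also needs both C2–O1 bonds to survive, which the base-free and nearly non-polar medium at room temperature secures, since the rhodium enolate is protonated faster than it undergoes β-aryloxy elimination and the finished flavanone units are not enolised. The cheap chromone 4 is used in excess so that protodeboronation remains the only loss pathway of the valuable partner 13.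

Step 10
Reactants: 14 tetra-O-benzyl ether of the target
Product: 15 7-O-methyltetrahydroochnaflavone (2S and 2''S)
Conditions: H2 (1 atm), Pd/C (10 wt %), THF/MeOH (1:1), rt
Reagents that add atoms: none
Why: Catalytic hydrogenolysis removes the four primary O-benzyl groups under neutral conditions, where neither stereocentre can racemise by base-induced ring opening, and the secondary, ring-bound C2–O1 benzylic ethers react much more slowly.

Compound list
1 | 5,7-dihydroxychromone | O=c1ccoc2cc(O)cc(O)c12 | starting material
2 | 5-hydroxy-7-methoxychromone | COc1cc(O)c2c(=O)ccoc2c1 | intermediate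
3 | 5-(benzyloxy)-7-methoxychromone | COc1cc(OCc3ccccc3)c2c(=O)ccoc2c1 | intermediate
4 | 5,7-bis(benzyloxy)chromone | O=c1ccoc2cc(OCc3ccccc3)cc(OCc3ccccc3)c12 | intermediate
5 | 2-(benzyloxy)phenol | Oc1ccccc1OCc1ccccc1 | starting material
6 | 1-chloro-4-iodobenzene | Clc1ccc(I)cc1 | starting material
7 | 1-(benzyloxy)-2-(4-chlorophenoxy)benzene | Clc1ccc(Oc2ccccc2OCc2ccccc2)cc1 | intermediate
8 | 1-(benzyloxy)-4-bromo-2-(4-chlorophenoxy)benzene | Clc1ccc(Oc2cc(Br)ccc2OCc2ccccc2)cc1 | intermediate
9 | [4-(benzyloxy)-3-(4-chlorophenoxy)phenyl]lithium (not isolated) | [Li]c1ccc(OCc2ccccc2)c(Oc2ccc(Cl)cc2)c1 | intermediate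
10 | lithium [4-(benzyloxy)-3-(4-chlorophenoxy)phenyl]triisopropoxyborate (not isolated) | [Li+].CC(C)O[B-](OC(C)C)(OC(C)C)c1ccc(OCc2ccccc2)c(Oc2ccc(Cl)cc2)c1 | intermediate
11 | [4-(benzyloxy)-3-(4-chlorophenoxy)phenyl]boronic acid | OB(O)c1ccc(OCc2ccccc2)c(Oc2ccc(Cl)cc2)c1 | intermediate
12 | (2S)-5-(benzyloxy)-2-[4-(benzyloxy)-3-(4-chlorophenoxy)phenyl]-7-methoxychroman-4-one | COc1cc(OCc3ccccc3)c2c(c1)O[C@H](c1ccc(OCc3ccccc3)c(Oc3ccc(Cl)cc3)c1)CC2=O | intermediate
13 | [4-[2-(benzyloxy)-5-[(2S)-5-(benzyloxy)-7-methoxy-4-oxochroman-2-yl]phenoxy]phenyl]boronic acid | COc1cc(OCc3ccccc3)c2c(c1)O[C@H](c1ccc(OCc3ccccc3)c(Oc3ccc(B(O)O)cc3)c1)CC2=O | intermediate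
14 | (2S)-5,7-bis(benzyloxy)-2-[4-[2-(benzyloxy)-5-[(2S)-5-(benzyloxy)-7-methoxy-4-oxochroman-2-yl]phenoxy]phenyl]chroman-4-one | COc1cc(OCc3ccccc3)c2c(c1)O[C@H](c1ccc(OCc3ccccc3)c(Oc3ccc([C@@H]4CC(=O)c5c(OCc6ccccc6)cc(OCc6ccccc6)cc5O4)cc3)c1)CC2=O | intermediate
15 | 7-O-methyltetrahydroochnaflavone (2S,2''S) | COc1cc(O)c2c(c1)O[C@H](c1ccc(O)c(Oc3ccc([C@@H]4CC(=O)c5c(O)cc(O)cc5O4)cc3)c1)CC2=O | target

Total step count: 10. Longest linear sequence: 7 steps (steps 4, 5, 6, 7, 8, 9 and 10, from 2-(benzyloxy)phenol).

Steps most likely to fail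

Step 9. Insertion of the electron-rich 5,7-dialkoxychromone into the aryl–rhodium bond may be so slow that protodeboronation of the valuable boronic acid wins, or β-aryloxy elimination of the rhodium enolate may open ring C.
- The fallback redesigns the acceptor and the endgame. It sets out from 1 and 13 and comes back at 15.
- Compound 1 is peracetylated (Ac2O, pyridine, rt) to 4-oxo-4H-chromene-5,7-diyl diacetate F1. In F1 the two ring oxygens no longer donate strongly into the C4 carbonyl, so C2 is more electrophilic.
- The same rhodium-catalysed addition of 13 to F1 should give (2S)-2-[4-[2-(benzyloxy)-5-[(2S)-5-(benzyloxy)-7-methoxy-4-oxochroman-2-yl]phenoxy]phenyl]-4-oxochroman-5,7-diyl diacetate F2.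
- Base-free acid methanolysis (HCl from AcCl, MeOH/CH2Cl2, rt) should give (2S)-2-[4-[2-(benzyloxy)-5-[(2S)-5-(benzyloxy)-7-methoxy-4-oxochroman-2-yl]phenoxy]phenyl]-5,7-dihydroxychroman-4-one F3.
- Hydrogenolysis of the two remaining benzyl ethers (H2, Pd/C, THF/MeOH) leads to 15.

Step 8. Hydrodechlorination, partial reduction of the ketone by the diboron/ethanol system, or erosion of configuration at C2 by acetate-mediated enolisation and ring opening in hot protic solvent may occur. The free boronic acid is also hard to purify.
- The fallback brings the boron in as a chromatographable ester in an aprotic medium and unmasks it oxidatively at neutral pH. It sets out from 12 and comes back at 13.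
- Borylation with B2pin2 (Pd2(dba)3, XPhos, KOAc, 1,4-dioxane, 90 °C) should give (2S)-5-(benzyloxy)-2-[4-(benzyloxy)-3-[4-(4,4,5,5-tetramethyl-1,3,2-dioxaborolan-2-yl)phenoxy]phenyl]-7-methoxychroman-4-one F4, which is purified on silica.
- Cleavage of the pinacol unit with NaIO4 and NH4OAc in acetone/water at rt gives 13.

Step 10. Over-reduction may occur, either by hydrogenolysis of the benzylic C2–O1 bonds to dihydrochalcones or by reduction of the C4 ketones. The hindered 5-O-benzyl groups may also be cleaved incompletely.
- The fallback replaces hydrogenolysis by Lewis-acid dealkylation with a cation scavenger. It sets out from 14 and comes back at 15.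
- BCl3 and pentamethylbenzene in CH2Cl2 at −78 °C should remove all four benzyl groups as benzyl cations trapped by the arene.
- The 7-OMe group has no neighbouring carbonyl for chelation and should stay.
- This fallback makes no new compound (F0).

Further compounds
F1 | step 9 | 4-oxo-4H-chromene-5,7-diyl diacetate | CC(=O)Oc1cc(OC(C)=O)c2c(=O)ccoc2c1
F2 | step 9 | (2S)-2-[4-[2-(benzyloxy)-5-[(2S)-5-(benzyloxy)-7-methoxy-4-oxochroman-2-yl]phenoxy]phenyl]-4-oxochroman-5,7-diyl diacetate | COc1cc(OCc3ccccc3)c2c(c1)O[C@H](c1ccc(OCc3ccccc3)c(Oc3ccc([C@@H]4CC(=O)c5c(OC(C)=O)cc(OC(C)=O)cc5O4)cc3)c1)CC2=O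
F3 | step 9 | (2S)-2-[4-[2-(benzyloxy)-5-[(2S)-5-(benzyloxy)-7-methoxy-4-oxochroman-2-yl]phenoxy]phenyl]-5,7-dihydroxychroman-4-one | COc1cc(OCc3ccccc3)c2c(c1)O[C@H](c1ccc(OCc3ccccc3)c(Oc3ccc([C@@H]4CC(=O)c5c(O)cc(O)cc5O4)cc3)c1)CC2=O
F4 | step 8 | (2S)-5-(benzyloxy)-2-[4-(benzyloxy)-3-[4-(4,4,5,5-tetramethyl-1,3,2-dioxaborolan-2-yl)phenoxy]phenyl]-7-methoxychroman-4-one | COc1cc(OCc3ccccc3)c2c(c1)O[C@H](c1ccc(OCc3ccccc3)c(Oc3ccc(B4OC(C)(C)C(C)(C)O4)cc3)c1)CC2=O
F0 | step 10 | none | none
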